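Ring A of the target is a phloroglucinol whose benzoyl-bearing carbon C1 lies between the oxygenated carbons C2 and C6. The key step exploits this C6–OH/C1–acyl pair: both the C1–carbonyl bond and the C6–O bond are made at once when an aryne carrying the C2 ether takes up benzoic acid, oxygen first at C6, and the acyl group then shifts to C1; no ring is formed. The precursor is an ortho-trimethylsilyl aryl triflate that already holds the complete, silyl-protected (R)-hydroxy side chain between two MOM ethers; its stereocentre comes unchanged from methyl (R)-glycidate.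

Key step: step 11

Remark on the chemistry: the side chain is built on the ring from a glycidic ester, whose epoxide can be opened only at its CH2 group; an alkenyl oxirane would offer an aryl nucleophile two further sites of attack (the allylic carbon and the alkene terminus).

Step 1
Reactants: 1 phloroglucinol (benzene-1,3,5-triol)
Product: 2 5-(triisopropylsilyloxy)benzene-1,3-diol
Conditions: TIPSCl (1.0 equiv), imidazole, DMF, 0 °C → rt
Reagents that add atoms: chlorotri(propan-2-yl)silane (TIPSCl), CC(C)[Si](Cl)(C(C)C)C(C)C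
Why: Silyl ether formation at one of three equivalent phenols; with one equivalent of the bulky chloride the mono-ether should be the main product, separable by chromatography from triol (recycled) and bis-ether.

Step 2
Reactants: 2 mono-TIPS phloroglucinol
Product: 3 [3,5-bis(methoxymethoxy)phenoxy]tri(propan-2-yl)silane
Conditions: MOMCl (2.5 equiv), i-Pr2NEt, CH2Cl2, 0 °C → rt
Reagents that add atoms: chloro(methoxy)methane (MOMCl), COCCl
Why: Double O-alkylation of the two remaining phenols with the chloromethyl ether under amine base (MOM protection), which also installs the two groups that later direct lithiation.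

Step 3
Reactants: 3 bis-MOM TIPS arene; 4 methyl (2R)-oxirane-2-carboxylate (methyl (R)-glycidate)
Product: 7 methyl (2R)-3-[2,6-bis(methoxymethoxy)-4-(triisopropylsilyloxy)phenyl]-2-hydroxypropanoate, via aryllithium 5 (not isolated), via arylmagnesium bromide 6 (not isolated)
Conditions: n-BuLi, THF, 0 °C; MgBr2·OEt2, −20 °C; CuBr·SMe2 (10 mol%), then 4, −40 → −20 °C
Reagents that add atoms: none
Why: Directed ortho-lithiation occurs at the only position flanked by both MOM ethers, and after transmetalation the copper-catalysed aryl Grignard reagent opens the epoxide of 4 by SN2 attack at its unsubstituted CH2 (the usual β-opening of glycidic esters) faster than it adds to the ester at low temperature; no bond to C2 is made or broken, so the (R) centre of 4 becomes the (R) carbinol of 7.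

Step 4
Reactants: 7 hydroxy ester
Product: 8 methyl (2R)-3-[2,6-bis(methoxymethoxy)-4-(triisopropylsilyloxy)phenyl]-2-(tert-butyldimethylsilyloxy)propanoate
Conditions: TBSCl, imidazole, DMF, rt
Reagents that add atoms: tert-butylchlorodimethylsilane (TBSCl), CC(C)(C)[Si](C)(C)Cl
Why: Standard silylation of a secondary α-hydroxy ester under mild amine-base conditions; the stereocentre is not involved.

Step 5
Reactants: 8 silyloxy ester
Product: 9 (2R)-3-[2,6-bis(methoxymethoxy)-4-(triisopropylsilyloxy)phenyl]-2-(tert-butyldimethylsilyloxy)-N-methoxy-N-methylpropanamide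
Conditions: MeNH(OMe)·HCl, i-PrMgCl, THF, −20 → 0 °C
Reagents that add atoms: N,O-dimethylhydroxylamine hydrochloride, CNOC.Cl
Why: Ester aminolysis by the chloromagnesium amide of N,O-dimethylhydroxylamine (Weinreb amide formation), which is fast at low temperature and should not enolise the α-silyloxy ester.

Step 6
Reactants: 9 Weinreb amide; 10 5-bromo-2-methylpent-2-ene
Product: 12 (2R)-1-[2,6-bis(methoxymethoxy)-4-(triisopropylsilyloxy)phenyl]-2-(tert-butyldimethylsilyloxy)-7-methyloct-6-en-3-one, via Grignard reagent 11 (not isolated)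
Conditions: 10, Mg, THF, rt; then 9, THF, 0 °C
Reagents that add atoms: none
Why: Weinreb ketone synthesis, in which the Grignard reagent adds once to give a stable magnesium chelate that releases the ketone only on aqueous work-up, leaving the α-stereocentre untouched.

Step 7
Reactants: 12 ketone
Product: 13 tert-butyl{[(2R)-1-[2,6-bis(methoxymethoxy)-4-(triisopropylsilyloxy)phenyl]-7-methyl-3-methylideneoct-6-en-2-yl]oxy}dimethylsilane
Conditions: Ph3PCH3Br, KOt-Bu, THF, 0 °C → rt
Reagents that add atoms: methyltriphenylphosphonium bromide, C[P+](c1ccccc1)(c1ccccc1)c1ccccc1.[Br-]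
Why: Wittig methylenation of the ketone with the non-stabilised ylide, which at low temperature should add to the carbonyl faster than it enolises the α-silyloxy ketone, so the (R) centre is kept.

Step 8
Reactants: 13 bis-silyl ether
Product: 14 4-[(2R)-2-(tert-butyldimethylsilyloxy)-7-methyl-3-methylideneoct-6-en-1-yl]-3,5-bis(methoxymethoxy)phenol
Conditions: TBAF (1.05 equiv), AcOH (1.05 equiv), THF, 0 °C
Reagents that add atoms: none
Why: Selective desilylation, since fluoride cleaves the aryl silyl ether (phenoxide leaving group) much faster than the hindered secondary alkyl TBS ether, and acetic acid keeps the medium from turning basic.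

Step 9
Reactants: 14 phenol
Product: 15 2-bromo-4-[(2R)-2-(tert-butyldimethylsilyloxy)-7-methyl-3-methylideneoct-6-en-1-yl]-3,5-bis(methoxymethoxy)phenol
Conditions: NBS (1.0 equiv), CH2Cl2, −78 °C
Reagents that add atoms: N-bromosuccinimide (NBS), O=C1CCC(=O)N1Br
Why: Electrophilic aromatic bromination of a strongly activated phenol; the only free ring positions are the two equivalent ones ortho to the hydroxyl, so one equivalent at low temperature should give a single monobromide before the alkenes react.

Step 10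
Reactants: 15 bromophenol
Product: 19 4-[(2R)-2-(tert-butyldimethylsilyloxy)-7-methyl-3-methylideneoct-6-en-1-yl]-3,5-bis(methoxymethoxy)-2-(trimethylsilyl)phenyl trifluoromethanesulfonate, via trimethylsilyl ether 16 (not isolated), via aryllithium 17 (not isolated), via lithium phenoxide 18 (not isolated)
Conditions: HMDS, THF, 65 °C, then evaporation; n-BuLi, THF, −100 °C; Tf2O, −100 → −78 °C
Reagents that add atoms: hexamethyldisilazane (HMDS), C[Si](C)(C)N[Si](C)(C)C; trifluoromethanesulfonic anhydride (Tf2O), O=S(=O)(OS(=O)(=O)C(F)(F)F)C(F)(F)F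
Why: O-silylation, then bromine–lithium exchange (faster than any deprotonation at −100 °C), then a 1,3 O→C silyl shift (retro-Brook rearrangement) driven by formation of the lithium phenoxide, which is trapped as the triflate.

Step 11
Reactants: 19 silyl aryl triflate; 20 benzoic acid
Product: 23 {3-[(2R)-2-(tert-butyldimethylsilyloxy)-7-methyl-3-methylideneoct-6-en-1-yl]-6-hydroxy-2,4-bis(methoxymethoxy)phenyl}(phenyl)methanone, via aryne 21 (not isolated), via aryl anion 22 (not isolated)
Conditions: CsF (4 equiv), PhCO2H (1.2 equiv), THF, 125 °C, sealed tube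
Reagents that add atoms: none
Why: Fluoride takes the trimethylsilyl group of 19 and triflate leaves from the neighbouring carbon, giving aryne 21, whose strained bond joins a carbon next to the ring C–H and a carbon next to a MOM ether. Cesium benzoate, formed in the flask, adds through oxygen to the carbon beside C–H, because the σ-withdrawing MOM oxygen distorts the aryne so that the distal carbon is the more electrophilic one and the negative charge builds up next to the ether, in aryl anion 22. Acyl transfer follows: the carbanion of 22 adds to the carbonyl of its own ortho benzoate in a four-centre, anionic Fries-type 1,3 O→C shift and collapses to the ketone phenoxide, the known insertion of arynes into the C–O bond of carboxylic acids that gives ortho-hydroxyaryl ketones. No ring is closed and no stereocentre is created; the side-chain centre is remote and untouched. The step needs regioselective O-attack, which the MOM ether at one aryne terminus and the unhindered C–H flank at the other secure, and it needs acyl transfer to outrun protonation of 22, which the high temperature in THF and near-stoichiometric acid favour. The alkyl TBS ether and the MOM ethers should tolerate CsF suspended in THF, and the slight excess of benzoate over aryne keeps the product phenoxide from being arylated.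

Step 12
Reactants: 23 protected benzophenone
Product: 24 {2,4,6-trihydroxy-3-[(2R)-2-hydroxy-7-methyl-3-methylideneoct-6-en-1-yl]phenyl}(phenyl)methanone (target)
Conditions: HCl (1 M) in MeOH, 0 °C → rt
Reagents that add atoms: none
Why: Acid-catalysed transacetalisation of both MOM ethers and solvolysis of the silyl ether in methanol; the carbinol C–O bond is not cleaved, and dilute acid at or below room temperature limits addition of the free ortho-phenol to the alkenes.

Compound list
1 | benzene-1,3,5-triol (phloroglucinol) | Oc1cc(O)cc(O)c1 | starting material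
2 | 5-(triisopropylsilyloxy)benzene-1,3-diol | CC(C)[Si](Oc1cc(O)cc(O)c1)(C(C)C)C(C)C | intermediate
3 | [3,5-bis(methoxymethoxy)phenoxy]tri(propan-2-yl)silane | COCOc1cc(OCOC)cc(O[Si](C(C)C)(C(C)C)C(C)C)c1 | intermediate
4 | methyl (2R)-oxirane-2-carboxylate | COC(=O)[C@H]1CO1 | starting material
5 | [2,6-bis(methoxymethoxy)-4-(triisopropylsilyloxy)phenyl]lithium | [Li]c1c(OCOC)cc(O[Si](C(C)C)(C(C)C)C(C)C)cc1OCOC | intermediate (not isolated)
6 | bromo[2,6-bis(methoxymethoxy)-4-(triisopropylsilyloxy)phenyl]magnesium | Br[Mg]c1c(OCOC)cc(O[Si](C(C)C)(C(C)C)C(C)C)cc1OCOC | intermediate (not isolated)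
7 | methyl (2R)-3-[2,6-bis(methoxymethoxy)-4-(triisopropylsilyloxy)phenyl]-2-hydroxypropanoate | COC(=O)[C@H](O)Cc1c(OCOC)cc(O[Si](C(C)C)(C(C)C)C(C)C)cc1OCOC | intermediate
8 | methyl (2R)-3-[2,6-bis(methoxymethoxy)-4-(triisopropylsilyloxy)phenyl]-2-(tert-butyldimethylsilyloxy)propanoate | COC(=O)[C@H](O[Si](C)(C)C(C)(C)C)Cc1c(OCOC)cc(O[Si](C(C)C)(C(C)C)C(C)C)cc1OCOC | intermediate
9 | (2R)-3-[2,6-bis(methoxymethoxy)-4-(triisopropylsilyloxy)phenyl]-2-(tert-butyldimethylsilyloxy)-N-methoxy-N-methylpropanamide | CON(C)C(=O)[C@H](O[Si](C)(C)C(C)(C)C)Cc1c(OCOC)cc(O[Si](C(C)C)(C(C)C)C(C)C)cc1OCOC | intermediate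
10 | 5-bromo-2-methylpent-2-ene | CC(C)=CCCBr | starting material
11 | bromo(4-methylpent-3-en-1-yl)magnesium | CC(C)=CCC[Mg]Br | intermediate (not isolated)
12 | (2R)-1-[2,6-bis(methoxymethoxy)-4-(triisopropylsilyloxy)phenyl]-2-(tert-butyldimethylsilyloxy)-7-methyloct-6-en-3-one | CC(C)=CCCC(=O)[C@H](O[Si](C)(C)C(C)(C)C)Cc1c(OCOC)cc(O[Si](C(C)C)(C(C)C)C(C)C)cc1OCOC | intermediate
13 | tert-butyl{[(2R)-1-[2,6-bis(methoxymethoxy)-4-(triisopropylsilyloxy)phenyl]-7-methyl-3-methylideneoct-6-en-2-yl]oxy}dimethylsilane | C=C(CCC=C(C)C)[C@H](O[Si](C)(C)C(C)(C)C)Cc1c(OCOC)cc(O[Si](C(C)C)(C(C)C)C(C)C)cc1OCOC | intermediate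
14 | 4-[(2R)-2-(tert-butyldimethylsilyloxy)-7-methyl-3-methylideneoct-6-en-1-yl]-3,5-bis(methoxymethoxy)phenol | C=C(CCC=C(C)C)[C@H](O[Si](C)(C)C(C)(C)C)Cc1c(OCOC)cc(O)cc1OCOC | intermediate
15 | 2-bromo-4-[(2R)-2-(tert-butyldimethylsilyloxy)-7-methyl-3-methylideneoct-6-en-1-yl]-3,5-bis(methoxymethoxy)phenol | C=C(CCC=C(C)C)[C@H](O[Si](C)(C)C(C)(C)C)Cc1c(OCOC)cc(O)c(Br)c1OCOC | intermediate
16 | {2-bromo-4-[(2R)-2-(tert-butyldimethylsilyloxy)-7-methyl-3-methylideneoct-6-en-1-yl]-3,5-bis(methoxymethoxy)phenoxy}trimethylsilane | C=C(CCC=C(C)C)[C@H](O[Si](C)(C)C(C)(C)C)Cc1c(OCOC)cc(O[Si](C)(C)C)c(Br)c1OCOC | intermediate (not isolated)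
17 | {3-[(2R)-2-(tert-butyldimethylsilyloxy)-7-methyl-3-methylideneoct-6-en-1-yl]-2,4-bis(methoxymethoxy)-6-(trimethylsilyloxy)phenyl}lithium | C=C(CCC=C(C)C)[C@H](O[Si](C)(C)C(C)(C)C)Cc1c(OCOC)cc(O[Si](C)(C)C)c([Li])c1OCOC | intermediate (not isolated)
18 | lithium 4-[(2R)-2-(tert-butyldimethylsilyloxy)-7-methyl-3-methylideneoct-6-en-1-yl]-3,5-bis(methoxymethoxy)-2-(trimethylsilyl)phenolate | C=C(CCC=C(C)C)[C@H](O[Si](C)(C)C(C)(C)C)Cc1c(OCOC)cc([O-])c([Si](C)(C)C)c1OCOC.[Li+] | intermediate (not isolated)
19 | 4-[(2R)-2-(tert-butyldimethylsilyloxy)-7-methyl-3-methylideneoct-6-en-1-yl]-3,5-bis(methoxymethoxy)-2-(trimethylsilyl)phenyl trifluoromethanesulfonate | C=C(CCC=C(C)C)[C@H](O[Si](C)(C)C(C)(C)C)Cc1c(OCOC)cc(OS(=O)(=O)C(F)(F)F)c([Si](C)(C)C)c1OCOC | intermediate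
20 | benzoic acid | OC(=O)c1ccccc1 | starting material
21 | tert-butyl{[(2R)-1-[2,6-bis(methoxymethoxy)-3,4-didehydrophenyl]-7-methyl-3-methylideneoct-6-en-2-yl]oxy}dimethylsilane (aryne) | C=C(CCC=C(C)C)[C@H](O[Si](C)(C)C(C)(C)C)CC1=C(OCOC)C#CC=C1OCOC | intermediate (not isolated)
22 | cesium 6-(benzoyloxy)-3-[(2R)-2-(tert-butyldimethylsilyloxy)-7-methyl-3-methylideneoct-6-en-1-yl]-2,4-bis(methoxymethoxy)benzen-1-ide | C=C(CCC=C(C)C)[C@H](O[Si](C)(C)C(C)(C)C)Cc1c(OCOC)cc(OC(=O)c2ccccc2)[c-]c1OCOC.[Cs+] | intermediate (not isolated)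
23 | {3-[(2R)-2-(tert-butyldimethylsilyloxy)-7-methyl-3-methylideneoct-6-en-1-yl]-6-hydroxy-2,4-bis(methoxymethoxy)phenyl}(phenyl)methanone | C=C(CCC=C(C)C)[C@H](O[Si](C)(C)C(C)(C)C)Cc1c(OCOC)cc(O)c(C(=O)c2ccccc2)c1OCOC | intermediate
24 | {2,4,6-trihydroxy-3-[(2R)-2-hydroxy-7-methyl-3-methylideneoct-6-en-1-yl]phenyl}(phenyl)methanone | C=C(CCC=C(C)C)[C@H](O)Cc1c(O)cc(O)c(C(=O)c2ccccc2)c1O | target

Total step count: 12
Longest linear sequence: 12 steps (1 → 24)

Steps most likely to fail

Step 11. The aryl anion 22 may be protonated before the acyl group shifts, which would leave an aryl benzoate without the ketone, and fluoride at 125 °C may slowly remove the side-chain silyl ether. The fallback avoids the aryne and sets out from 15. O-Benzoylation (BzCl, Et3N, DMAP, CH2Cl2) would give 2-bromo-4-[(2R)-2-(tert-butyldimethylsilyloxy)-7-methyl-3-methylideneoct-6-en-1-yl]-3,5-bis(methoxymethoxy)phenyl benzoate F1. Treatment with s-BuLi in THF at −95 °C would exchange bromine for lithium, and the aryllithium would take the benzoyl group from the neighbouring oxygen (anionic Fries rearrangement triggered by halogen–metal exchange). The route is rejoined at 23.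

Step 12. Under protic acid the free ortho-phenol may add across the protonated 1,1-disubstituted alkene (chroman formation), or the trisubstituted alkene may take up methanol. The fallback sets out from 23 and removes the groups in two stages without mineral acid. ZnBr2 and n-PrSH in CH2Cl2 at 0 °C would cleave both MOM ethers to give {3-[(2R)-2-(tert-butyldimethylsilyloxy)-7-methyl-3-methylideneoct-6-en-1-yl]-2,4,6-trihydroxyphenyl}(phenyl)methanone F2. Buffered fluoride (TBAF, AcOH, THF) would then remove the silyl group and arrive at 24.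

Step 3. Ring opening by the doubly ortho-substituted aryl metal may be sluggish, and attack at the ester carbonyl may compete. The fallback sets out from 3 and uses an epoxide without an ester. The aryllithium (n-BuLi, THF) would open (R)-benzyl glycidyl ether at its CH2 group in the presence of BF3·OEt2 at −78 °C to give (2R)-1-(benzyloxy)-3-[2,6-bis(methoxymethoxy)-4-(triisopropylsilyloxy)phenyl]propan-2-ol F3. Silylation (TBSCl, imidazole, DMF) would give {[(2R)-1-(benzyloxy)-3-[2,6-bis(methoxymethoxy)-4-(triisopropylsilyloxy)phenyl]propan-2-yl]oxy}(tert-butyl)dimethylsilane F4. Hydrogenolysis (H2, Pd/C, EtOAc) would give (2R)-3-[2,6-bis(methoxymethoxy)-4-(triisopropylsilyloxy)phenyl]-2-(tert-butyldimethylsilyloxy)propan-1-ol F5. Oxidation (TEMPO, PhI(OAc)2, MeCN–H2O) would give (2R)-3-[2,6-bis(methoxymethoxy)-4-(triisopropylsilyloxy)phenyl]-2-(tert-butyldimethylsilyloxy)propanoic acid F6. Amide coupling with MeNH(OMe)·HCl (EDC·HCl, i-Pr2NEt, CH2Cl2) returns to the route at 9.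

Further compounds
F1 | step 11 | 2-bromo-4-[(2R)-2-(tert-butyldimethylsilyloxy)-7-methyl-3-methylideneoct-6-en-1-yl]-3,5-bis(methoxymethoxy)phenyl benzoate | C=C(CCC=C(C)C)[C@H](O[Si](C)(C)C(C)(C)C)Cc1c(OCOC)cc(OC(=O)c2ccccc2)c(Br)c1OCOC
F2 | step 12 | {3-[(2R)-2-(tert-butyldimethylsilyloxy)-7-methyl-3-methylideneoct-6-en-1-yl]-2,4,6-trihydroxyphenyl}(phenyl)methanone | C=C(CCC=C(C)C)[C@H](O[Si](C)(C)C(C)(C)C)Cc1c(O)cc(O)c(C(=O)c2ccccc2)c1O
F3 | step 3 | (2R)-1-(benzyloxy)-3-[2,6-bis(methoxymethoxy)-4-(triisopropylsilyloxy)phenyl]propan-2-ol | c1ccccc1COC[C@H](O)Cc1c(OCOC)cc(O[Si](C(C)C)(C(C)C)C(C)C)cc1OCOC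
F4 | step 3 | {[(2R)-1-(benzyloxy)-3-[2,6-bis(methoxymethoxy)-4-(triisopropylsilyloxy)phenyl]propan-2-yl]oxy}(tert-butyl)dimethylsilane | c1ccccc1COC[C@H](O[Si](C)(C)C(C)(C)C)Cc1c(OCOC)cc(O[Si](C(C)C)(C(C)C)C(C)C)cc1OCOC
F5 | step 3 | (2R)-3-[2,6-bis(methoxymethoxy)-4-(triisopropylsilyloxy)phenyl]-2-(tert-butyldimethylsilyloxy)propan-1-ol | OC[C@H](O[Si](C)(C)C(C)(C)C)Cc1c(OCOC)cc(O[Si](C(C)C)(C(C)C)C(C)C)cc1OCOC
F6 | step 3 | (2R)-3-[2,6-bis(methoxymethoxy)-4-(triisopropylsilyloxy)phenyl]-2-(tert-butyldimethylsilyloxy)propanoic acid | OC(=O)[C@H](O[Si](C)(C)C(C)(C)C)Cc1c(OCOC)cc(O[Si](C(C)C)(C(C)C)C(C)C)cc1OCOC
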